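Per minute was the unit I wanted here, since it lets E and G, the two charged species that take up X, be set side by side.

E 0.13 M; J 0.950 equiv; G 0.0390 M; time 5.0 d; volume of the second phase over the first 0.50

    X ⇌ J, rate k1*([X] - [J]/K1) per volume of the first phase (K1 = 2.1, k1 = 8.8 × 10⁻⁴ /min)
    X + G → X.G (k2 = 0.011 /M/min)
    X + E.X → X.E.X (k3 = 0.0026 /M/min)
    E + X → E.X (k4 = 0.0050 /M/min)

- midnight: doubling the amount of J, all else as stated
- spring: doubling the transfer coefficient of step 1, all else as stated

* amount of E.X at 5.0 d, in percent of the E charged
* the change that raises the amount of E.X at 5.0 d, in percent of the E charged most ("none" if none brings more than 2 percentage points) (midnight / spring / none)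
* amount of E.X at 5.0 d, in percent of the E charged, after spring

- in the second phase: J; everything else is in the first
- charges count per volume of the first phase; a concentration in a rate is the amount of a species over the volume of its own phase; every rate counts per litre of the first phase
- run time (flask): 5.0 d

I followed one molecule of X in the flask. At the charge, E takes it at 6.50 × 10⁻⁴ /min and G at 4.29 × 10⁻⁴ /min, half-lives of 0.74 d and 1.1 d, so E is the likelier partner, at odds of 1.52. E and G meet the same X, so with the charges divided out of these odds, the fractions left obey e = g^s, where s = k4/k2 = 0.455 is the selectivity factor. With u = k3/k4 = 0.520, the fraction y of E.X is e^u minus e, over one minus u.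

I tried g = 0.167. Then e = 0.443 and y = 44.1 %, and the X used is 0.923 of the E charged, less than the 0.950 of J. That was my figure for y near the end of the reagent, and I expected somewhat less at 5.0 d. With nothing coming back, J has a half-life of 0.574 d, shorter than the run, so I chose midnight over spring.

The forecast gave 40.4 %, midnight and 41.5 %, “because partitioning limits the rate”. The flask gave 40.3 %, and midnight won with 8.2 percentage points against 1.1 points, spring reaching 41.4 %.

At 5.00 d the flask's G stood at 23.1 %, and s turns that into e = 51.3 %, with E read at 51.4 %. The neighbour flask with 0.33 M of E had G at 11.3 % at 5.00 d. The same s gives e = 37.0 %, with its E read at 37.0 %. From that e, y comes to 47.1 %, and the neighbour flask's E.X read 47.1 %.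

Its constants were chosen freely; the rest is arithmetic.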